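**Retrosynthetic overview**
- The target is an achiral ester with one benzene ring that is bought, not built; no ring is formed and no stereocentre has to be set.
- Key disconnection (new step): the ArCH2–CH2CO2R bond, cut to the parent p-quinone methide (released from a 4-hydroxybenzyl sulfone) plus hexacosyl hydrogen malonate as a traceless acetate enolate (decarboxylative 1,6-addition).
- Hexacosyl hydrogen malonate comes from 1-hexacosanol and Meldrum's acid (ester C–O bond); the sulfone comes from 4-hydroxybenzyl alcohol and sodium p-toluenesulfinate (C–S bond).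
- Convergent, 2 + 1 steps, no protecting groups: the free phenol is the activating group for the C–C bond formation.

Assumption: the SMILES has no stereocentre, so "single enantiomer" does not apply; the alkyl chain is read as unbranched n-hexacosyl (26 carbons).

**Step 1**
Reactants: 1 hexacosan-1-ol; 2 Meldrum's acid (2,2-dimethyl-1,3-dioxane-4,6-dione)
Product: 3 hexacosyl hydrogen malonate (3-(hexacosyloxy)-3-oxopropanoic acid)
Conditions: 2 (1.1 equiv), PhMe, 100 °C, 5 h
Reagents that add atoms: none
Why: Thermal alcoholysis (ring-opening acylation) of Meldrum's acid by the primary alcohol gives only the mono-ester of malonic acid with loss of acetone, and no stereocentre is formed.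

**Step 2**
Reactants: 4 4-(hydroxymethyl)phenol (4-hydroxybenzyl alcohol)
Product: 5 4-[(4-methylbenzenesulfonyl)methyl]phenol
Conditions: TolSO2Na (1.5 equiv), HCO2H–H2O (1:1), 40 °C, 12 h
Reagents that add atoms: sodium 4-methylbenzenesulfinate, Cc1ccc(cc1)S(=O)[O-].[Na+]
Why: Acid-promoted SN1-type substitution in which the p-hydroxy-stabilised benzylic cation is captured at sulfur by the soft sulfinate (used in excess to outrun phenolic self-condensation), giving the stable crystalline sulfone (sulfinate S-alkylation).

**Step 3**
Reactants: 3 hexacosyl hydrogen malonate; 5 4-[(4-methylbenzenesulfonyl)methyl]phenol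
Product: 8 hexacosyl 3-(4-hydroxyphenyl)propanoate, via p-quinone methide 6 (not isolated), via benzylmalonic half-ester 7 (not isolated)
Conditions: 3 (1.3 equiv), DBU (2.6 equiv), MgCl2 (20 mol %), PhMe–DMF (4:1), 40 °C, slow addition of 5 over 4 h; then 100 °C, 3 h
Reagents that add atoms: none
Why: Proposed new method: a sulfinate-buffered decarboxylative 1,6-addition of a malonic acid half-oxyester to the unhindered parent p-quinone methide; the DBU phenoxide of 5 expels p-toluenesulfinate (1,6-elimination) to give 6, and sulfinate re-adds reversibly so that free 6 stays low; heteroatom adducts (carboxylate-O, phenoxide-O, DBU-N) are all p-hydroxybenzyl–X species that revert to 6, whereas C-attack by the Mg(II)/amine-enolised carboxylate of 3 at the exocyclic CH2 is made irreversible by aromatisation and gives racemic 7, whose amidinium carboxylate loses CO2 at 100 °C to leave the achiral ester 8; the closest known reaction types are amine-catalysed decarboxylative 1,6-additions of malonic half-thioesters and β-keto acids to stabilised (2,6-di-tert-butyl, δ-aryl) p-quinone methides and base-triggered sulfone-to-quinone-methide alkylations, neither shown for the parent unsubstituted p-quinone methide with a half-oxyester.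

**Compound list**
1 | hexacosan-1-ol | CCCCCCCCCCCCCCCCCCCCCCCCCCO | starting material
2 | Meldrum's acid (2,2-dimethyl-1,3-dioxane-4,6-dione) | CC1(C)OC(=O)CC(=O)O1 | starting material
3 | hexacosyl hydrogen malonate (3-(hexacosyloxy)-3-oxopropanoic acid) | CCCCCCCCCCCCCCCCCCCCCCCCCCOC(=O)CC(=O)O | intermediate
4 | 4-(hydroxymethyl)phenol (4-hydroxybenzyl alcohol) | OCc1ccc(O)cc1 | starting material
5 | 4-[(4-methylbenzenesulfonyl)methyl]phenol | Cc1ccc(cc1)S(=O)(=O)Cc1ccc(O)cc1 | intermediate
6 | 4-methylidenecyclohexa-2,5-dien-1-one (parent p-quinone methide, not isolated) | C=C1C=CC(=O)C=C1 | intermediate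
7 | 2-[(4-hydroxyphenyl)methyl]-3-(hexacosyloxy)-3-oxopropanoic acid (racemic, not isolated; its stereocentre is lost on decarboxylation) | CCCCCCCCCCCCCCCCCCCCCCCCCCOC(=O)C(Cc1ccc(O)cc1)C(=O)O | intermediate
8 | hexacosyl 3-(4-hydroxyphenyl)propanoate | CCCCCCCCCCCCCCCCCCCCCCCCCCOC(=O)CCc1ccc(O)cc1 | target

**Totals**
Total step count: 3. Longest linear sequence: 2 steps (1 → 3 → 8, or 4 → 5 → 8).

**Steps most likely to fail, with fallbacks**

Step 3 (the proposed new step) is the most likely to fail. The risks are oligomerisation of 6 through ortho-C attack of phenoxides, double benzylation of 3, and sluggish C-nucleophilicity of the half-oxyester. The fallback is known chemistry and sets out from 3. A Knoevenagel–Doebner condensation of 3 with commercial 4-hydroxybenzaldehyde (cat. piperidine, pyridine, 90 °C) gives hexacosyl (2E)-3-(4-hydroxyphenyl)prop-2-enoate F3 with decarboxylation. Hydrogenation of the alkene of F3 (H2 1 atm, 10% Pd/C, THF–EtOAc, 40 °C) then comes back to the route at 8.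

Step 2 is second. The risk is acid-induced self-condensation of 4 to phenolic oligomers before sulfinate capture. The fallback sets out from 4 and makes the C–S bond with a much stronger sulfur nucleophile, then adjusts the oxidation state. Heating 4 with 4-methylbenzenethiol in water at 90 °C gives 4-{[(4-methylphenyl)sulfanyl]methyl}phenol F2. Oxidation of F2 (30% H2O2, cat. Na2WO4, MeOH–EtOAc, 50 °C) comes back to the route at 5.

Step 1 is third. The risks are incomplete conversion of the waxy, poorly soluble alcohol and partial thermal decarboxylation of 3 to hexacosyl acetate. The fallback sets out from 1 and avoids heating. Steglich esterification of 1 with commercial 3-tert-butoxy-3-oxopropanoic acid (DCC, cat. DMAP, CH2Cl2, 25 °C) gives tert-butyl hexacosyl propanedioate F1. Cleavage of the tert-butyl ester of F1 (TFA–CH2Cl2 1:3, 25 °C) comes back to the route at 3.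

**Further compounds**
F1 | step 1 | tert-butyl hexacosyl propanedioate | CCCCCCCCCCCCCCCCCCCCCCCCCCOC(=O)CC(=O)OC(C)(C)C
F2 | step 2 | 4-{[(4-methylphenyl)sulfanyl]methyl}phenol | Cc1ccc(SCc2ccc(O)cc2)cc1
F3 | step 3 | hexacosyl (2E)-3-(4-hydroxyphenyl)prop-2-enoate | CCCCCCCCCCCCCCCCCCCCCCCCCCOC(=O)/C=C/c1ccc(O)cc1
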